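A ratio of 1.00 Z per D in the violet flask is the symmetric case, the balanced charge of a step-growth recipe. If one Z makes one Q from one D, the zero of the scale is Q at 100%, with neither partner over.

| flask | D | Z | temperature | remark | time |
|---|---|---|---|---|---|
| violet | 20 mM | 20 mM | 60 °C | the very flask that is asked about, followed so far |  |
| grey | 13 mM | 20 mM | 45 °C | run made earlier |  |
| flask | 20 mM | 20.0 mM | 60 °C |  | 6.0 d |

| violet: time / h | violet: Q / % | grey: time / h | grey: Q / % |
|---|---|---|---|
| 10.0 | 45.9 | 5.00 | 16.4 |
| 20.0 | 46.9 | 15.0 | 37.3 |
| 50.0 | 46.6 | 30.0 | 54.3 |
| 120 | 46.5 | 40.0 | 59.9 |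

(scatter of a reading: 0.5 percentage points)

- what is added takes up no volume worth counting
- a reading or a percentage of Q counts all its forms, free or not

- winter: at 6.0 d add D, 50.0% of the amount charged, then wait 6.0 d
- noon: at 6.0 d add Z, 50.0% of the amount charged, then wait 6.0 d
- dusk: change nothing and wait 6.0 d more
- dawn: at 6.0 d raise the temperature by 25 K, then wait 6.0 d

1. Q, in percent of the D first charged, at 6.0 d
2. the option that brings most further Q ("none" if no option brings more than 2 percentage points) (winter / noon / dusk / dawn / none)
3. Q present, in percent of the D first charged, after dusk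
4. Q present, in percent of the D first charged, after dawn

The violet flask stands far from that zero. Its last readings average 46.7%, which gives:

cQ = 46.7% × 20 mM = 9.33 mM
cD = 20 mM − 9.33 mM = 10.7 mM
f = cQ / cZ charged = 9.33 mM / 20 mM = 0.467

This f is the Z share, the Q finally made per Z charged. It means something if the stop is a Z budget: free cZ = 0, the rest of Z lost elsewhere, and Z the limiting reagent despite the equal charge. The other reading is a balance with free Z equal to free D, and that is the weak link.

The grey run bears on it. Its hourly gain, as a fraction of the D charged, falls from 0.0113 /h to 0.00560 /h, to half over 12.5 h. An exponential tail from the midpoint of the last interval then gives: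

grey limit = 57.1% + 0.00560 /h × 12.5 h / 0.693 = 67.2%
grey Z share = 67.2% × 13 mM / 20 mM = 0.437

That stands beside 0.467, with another D charge and another temperature. The two runs differ in both settings, and a Z budget shared with a loss of Z need not give one fixed share, so the closeness proves nothing. This reckoning still commits to the budget, as a judgement, and carries f on. Q stays near 46.7% after dusk and after dawn, winter adds nothing, and noon adds:

f × 50.0% × 20.0 mM / 20 mM = 23 percentage points

The forecast agrees on 46.5% now, 46.5% after dusk and noon as best, but parts on dawn. It reads the stop as one that “suggests an exothermic equilibrium” and puts dawn at 28%.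

The flask gives 46.6% now, noon as best, 46.6% after dusk and 46.6% after dawn.

    D + Z → Q, rate k1*[D]*[Z]^0.5 (k = 0.0160 /M^0.5/min, Ea = 75.0 kJ/mol)
    L ⇌ Q, rate k2*(cs2 - [Q]) while solid is left; crystals form when [Q] > cs2 (solubility = 3.20 mM, k = 0.0210 /min)
    Z → X (k = 0.00330 /min, Ea = 108 kJ/mol)
    (constants at 60 °C)

Dawn stands 19 points above the forecast, and free Z in the flask is 0% of its charge at 144 h. Noon brings 21 points against the 23 points reckoned from the Z share. On a neighbour flask with 12 mM of Z, the other charges as in the violet flask, f gives 28.0% of the D charged, and that flask holds 32.9%.

The runs come from a simulation with made-up constants; scatter was added.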